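Ring A (labdane numbering) is a masked isophorone. The quaternary junction carbon C10 lies β to the C2 oxygen, and the cis junction (H-5 and CH3-20 on one face) places C6 and C9 together on the other face. Everything rests on the C9–C10 bond. The precursor is a monocyclic 4-substituted isophorone that already holds C5, C6, the butenolide and a stereodefined tetrasubstituted enol triflate (C8=C9). A palladium-catalysed reductive Heck cyclisation closes ring B in one operation. It builds quaternary C10 and the cis fusion under control of C5, keeps the C8=C9 alkene, leaves a C2 ketone for convex-face reduction and frees the C17 acid from its allyl ester.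

Key step: step 10

Remark: labdane numbering is used for all compounds (C1–C10 decalin carbons, C11/C12 chain, C13–C16 butenolide, C17 on C8, C18/C19 on C4, C20 on C10). In it the target is 2S,5R,6S,10S, that is 2α-OH, 6α-OH, H-5 β and CH3-20 β.
Remark: (R)-α-ionone (natural-grade flavour chemical) and 4-(bromomethyl)furan-2(5H)-one (catalogue building block) are taken as purchasable.

Step 1
Reactants: 1 (R)-α-ionone
Product: 3 (4S)-4-hydroxy-4-[(1R)-2,6,6-trimethylcyclohex-2-en-1-yl]butan-2-one, via pinacol boronate 2 (not isolated)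
Conditions: B2pin2, CuCl (cat.), NaOtBu (cat.), Josiphos SL-J001 (enantiomer matched to the substrate bias), MeOH, THF, 23 °C; then NaBO3·4H2O, THF/H2O, 23 °C
Reagents that add atoms: bis(pinacolato)diboron CC1(C)OB(OC1(C)C)B1OC(C)(C)C(C)(C)O1 (boron of 2); sodium perborate [Na+].[Na+].O[B-]1(O)OO[B-](O)(O)OO1 (oxygen of 3)
Why: Copper-catalysed conjugate borylation of the E-enone followed by stereoretentive C–B oxidation, in which boron should reach C6 anti to the quaternary C4 in the conformer with H-5 eclipsing the alkene (Felkin–Anh-type induction reinforced by the matched ligand), which sets 6S.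

Step 2
Reactants: 3 (4S)-4-hydroxy-4-[(1R)-2,6,6-trimethylcyclohex-2-en-1-yl]butan-2-one
Product: 4 (4S)-4-[(tert-butyldimethylsilyl)oxy]-4-[(1R)-2,6,6-trimethylcyclohex-2-en-1-yl]butan-2-one
Conditions: TBSCl, imidazole, DMF, 23 °C
Reagents that add atoms: tert-butyldimethylsilyl chloride CC(C)(C)[Si](C)(C)Cl
Why: Standard silyl ether formation under weakly basic conditions that should cause neither retro-aldol cleavage nor elimination, and the bulky group later biases the conformation of the cis-decalone.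

Step 3
Reactants: 4 (4S)-4-[(tert-butyldimethylsilyl)oxy]-4-[(1R)-2,6,6-trimethylcyclohex-2-en-1-yl]butan-2-one
Product: 5 (4R)-4-{(1S)-1-[(tert-butyldimethylsilyl)oxy]-3-oxobutyl}-3,5,5-trimethylcyclohex-2-en-1-one
Conditions: Rh2(cap)4 (cap = caprolactamate, 1 mol %), t-BuOOH, K2CO3, CH2Cl2, 23 °C
Reagents that add atoms: tert-butyl hydroperoxide CC(C)(C)OO
Why: Dirhodium-catalysed allylic C–H oxidation, which should take the only allylic CH2 of the ring alkene (C2) to the ketone as is usual for α-ionone-type rings, and no stereocentre is touched.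

Step 4
Reactants: 5 (4R)-4-{(1S)-1-[(tert-butyldimethylsilyl)oxy]-3-oxobutyl}-3,5,5-trimethylcyclohex-2-en-1-one
Product: 6 (2R)-2-[(tert-butyldimethylsilyl)oxy]-2-[(1R)-2,6,6-trimethyl-4-oxocyclohex-2-en-1-yl]ethyl acetate
Conditions: mCPBA, Sc(OTf)3 (cat.), CH2Cl2, 0 to 23 °C
Reagents that add atoms: 3-chloroperbenzoic acid OOC(=O)c1cccc(Cl)c1
Why: Baeyer–Villiger oxidation of the saturated methyl ketone, in which primary C7 migrates in preference to methyl while the electron-poor ring enone should be neither epoxidised nor oxidised at a comparable rate.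

Step 5
Reactants: 6 (2R)-2-[(tert-butyldimethylsilyl)oxy]-2-[(1R)-2,6,6-trimethyl-4-oxocyclohex-2-en-1-yl]ethyl acetate
Product: 7 (4R)-4-{(1R)-1-[(tert-butyldimethylsilyl)oxy]-2-hydroxyethyl}-3,5,5-trimethylcyclohex-2-en-1-one
Conditions: Novozym 435 (immobilised Candida antarctica lipase B), n-BuOH, MTBE, 35 °C
Reagents that add atoms: none
Why: Lipase-catalysed transesterification of an unhindered primary acetate, chosen because the neutral medium should allow neither 1,2-silyl migration nor epimerisation of the γ-position C5.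

Step 6
Reactants: 7 (4R)-4-{(1R)-1-[(tert-butyldimethylsilyl)oxy]-2-hydroxyethyl}-3,5,5-trimethylcyclohex-2-en-1-one
Product: 8 (4R)-4-{(1R)-1-[(tert-butyldimethylsilyl)oxy]-2-iodoethyl}-3,5,5-trimethylcyclohex-2-en-1-one
Conditions: I2, PPh3, imidazole, CH2Cl2, 0 to 23 °C
Reagents that add atoms: iodine [I][I]
Why: Appel-type iodination, an SN2 displacement of the alkoxyphosphonium group at primary C7 that leaves C5 and C6 untouched.

Step 7
Reactants: 9 allyl acetoacetate; 10 4-(bromomethyl)furan-2(5H)-one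
Product: 12 prop-2-en-1-yl 3-oxo-5-(5-oxo-2,5-dihydrofuran-3-yl)pentanoate, via acetoacetate dianion 11 (not isolated)
Conditions: NaH, THF, 0 °C; n-BuLi, 0 °C; 10, −78 °C; aq. HCl
Reagents that add atoms: none
Why: γ-Alkylation of an acetoacetate dianion, in which the more reactive terminal carbanion should displace the activated allylic bromide by SN2 at low temperature and so form C11–C12.

Step 8
Reactants: 8 (4R)-4-{(1R)-1-[(tert-butyldimethylsilyl)oxy]-2-iodoethyl}-3,5,5-trimethylcyclohex-2-en-1-one; 12 prop-2-en-1-yl 3-oxo-5-(5-oxo-2,5-dihydrofuran-3-yl)pentanoate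
Product: 13 prop-2-en-1-yl 2-{(2S)-2-[(tert-butyldimethylsilyl)oxy]-2-[(1R)-2,6,6-trimethyl-4-oxocyclohex-2-en-1-yl]ethyl}-3-oxo-5-(5-oxo-2,5-dihydrofuran-3-yl)pentanoate (both C8 epimers)
Conditions: K2CO3, DMF, 40 °C
Reagents that add atoms: none
Why: C-alkylation of a β-keto ester (soft enolate and primary iodide, SN2) forms C7–C8 in a medium too weakly basic to deprotonate C5, and the new centre C8 is erased in the next step.

Step 9
Reactants: 13 prop-2-en-1-yl 2-{(2S)-2-[(tert-butyldimethylsilyl)oxy]-2-[(1R)-2,6,6-trimethyl-4-oxocyclohex-2-en-1-yl]ethyl}-3-oxo-5-(5-oxo-2,5-dihydrofuran-3-yl)pentanoate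
Product: 14 prop-2-en-1-yl (2E)-2-{(2S)-2-[(tert-butyldimethylsilyl)oxy]-2-[(1R)-2,6,6-trimethyl-4-oxocyclohex-2-en-1-yl]ethyl}-5-(5-oxo-2,5-dihydrofuran-3-yl)-3-{[(trifluoromethyl)sulfonyl]oxy}pent-2-enoate
Conditions: DBU, Tf2O, CH2Cl2, −78 to 0 °C
Reagents that add atoms: trifluoromethanesulfonic anhydride O=S(=O)(OS(=O)(=O)C(F)(F)F)C(F)(F)F
Why: Stereoselective enol triflate formation from an α-substituted β-keto ester, in which the non-chelated amidinium enolate turns its ketone oxygen away from the ester carbonyl, so that O-sulfonylation should give the E isomer (OTf cis to C7), whereas lithium salts would give Z.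

Step 10
Reactants: 14 prop-2-en-1-yl (2E)-2-{(2S)-2-[(tert-butyldimethylsilyl)oxy]-2-[(1R)-2,6,6-trimethyl-4-oxocyclohex-2-en-1-yl]ethyl}-5-(5-oxo-2,5-dihydrofuran-3-yl)-3-{[(trifluoromethyl)sulfonyl]oxy}pent-2-enoate
Product: 16 (5R,6S,10S)-6-[(tert-butyldimethylsilyl)oxy]-2-oxolabda-8,13-dien-15,16-olid-17-oic acid (cis-fused, H-5 and CH3-20 both β), via free acid enol triflate 15 (not isolated)
Conditions: Pd(PPh3)4 (10 mol %), Et3N, HCO2H (slow addition), DMF, 25 to 70 °C
Reagents that add atoms: none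
Why: Zerovalent palladium first ionises the allyl ester (formate reduces the π-allyl unit to propene and leaves carboxylate 15) and then inserts into the C9–OTf bond, the vinylpalladium species adds syn across the enone bond C10=C1, and the palladium enolate is released by formate-derived hydride (decarboxylation, reductive elimination), which regenerates the catalyst. The closest known reaction type is the intramolecular reductive Heck reaction (formal conjugate vinylation) of vinyl triflates and halides onto β-substituted cyclohexenones, combined with the standard palladium/formate cleavage of allyl esters. Ring B closes in the 6-exo-trig mode (C9 onto C10, C1 stays outside the new ring). The only new stereocentre, C10, is controlled by C5: the three-atom tether C6–C7–C8 lets C9 reach C10 only on the face of ring A that carries C6, by axial attack with C6 pseudo-equatorial, so CH3-20 ends syn to H-5 (cis fusion), whereas a trans fusion would need a boat-like insertion geometry. The step needs insertion to outrun hydride capture of the vinylpalladium species (favoured by slow addition of formic acid and the intramolecular setting), the E geometry of 14 (palladium cis to C7 and trans to the carboxylate), and chemoselectivity for the ring enone (attack on the butenolide would need a four-membered ring).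

Step 11
Reactants: 16 (5R,6S,10S)-6-[(tert-butyldimethylsilyl)oxy]-2-oxolabda-8,13-dien-15,16-olid-17-oic acid
Product: 17 (2S,5R,6S,10S)-6-[(tert-butyldimethylsilyl)oxy]-2,17-dihydroxylabda-8,13-dien-15,16-olide
Conditions: BH3·THF, THF, −10 to 0 °C; then H2O
Reagents that add atoms: none
Why: Borane reduction, chemoselective for the carboxylic acid and the ketone over the conjugated lactone and the tetrasubstituted alkene; in the folded cis-decalone with the 6α-silyloxy group equatorial, axial C9 and the axial 4α-methyl shield the α face of C2, so hydride should arrive from the convex β face and set 2α-OH (2S).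

Step 12
Reactants: 17 (2S,5R,6S,10S)-6-[(tert-butyldimethylsilyl)oxy]-2,17-dihydroxylabda-8,13-dien-15,16-olide
Product: 18 (2S,5R,6S,10S)-2,6,17-trihydroxylabda-8,13-dien-15,16-olide (CNP0293367.1)
Conditions: HF·pyridine, pyridine, THF, 0 to 23 °C
Reagents that add atoms: none
Why: Fluoride-mediated desilylation under buffered, non-basic conditions that should leave the butenolide, the allylic alcohol and all four stereocentres unchanged.

Compound list
1 | (R)-α-ionone, (3E)-4-[(1R)-2,6,6-trimethylcyclohex-2-en-1-yl]but-3-en-2-one | CC1(C)CCC=C(C)[C@@H]1/C=C/C(C)=O | starting material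
2 | (4S)-4-(4,4,5,5-tetramethyl-1,3,2-dioxaborolan-2-yl)-4-[(1R)-2,6,6-trimethylcyclohex-2-en-1-yl]butan-2-one | CC1(C)CCC=C(C)[C@@H]1[C@@H](B2OC(C)(C)C(C)(C)O2)CC(C)=O | intermediate
3 | (4S)-4-hydroxy-4-[(1R)-2,6,6-trimethylcyclohex-2-en-1-yl]butan-2-one | CC1(C)CCC=C(C)[C@@H]1[C@@H](O)CC(C)=O | intermediate
4 | (4S)-4-[(tert-butyldimethylsilyl)oxy]-4-[(1R)-2,6,6-trimethylcyclohex-2-en-1-yl]butan-2-one | CC1(C)CCC=C(C)[C@@H]1[C@@H](O[Si](C)(C)C(C)(C)C)CC(C)=O | intermediate
5 | (4R)-4-{(1S)-1-[(tert-butyldimethylsilyl)oxy]-3-oxobutyl}-3,5,5-trimethylcyclohex-2-en-1-one | CC1(C)CC(=O)C=C(C)[C@@H]1[C@@H](O[Si](C)(C)C(C)(C)C)CC(C)=O | intermediate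
6 | (2R)-2-[(tert-butyldimethylsilyl)oxy]-2-[(1R)-2,6,6-trimethyl-4-oxocyclohex-2-en-1-yl]ethyl acetate | CC1(C)CC(=O)C=C(C)[C@@H]1[C@@H](O[Si](C)(C)C(C)(C)C)COC(C)=O | intermediate
7 | (4R)-4-{(1R)-1-[(tert-butyldimethylsilyl)oxy]-2-hydroxyethyl}-3,5,5-trimethylcyclohex-2-en-1-one | CC1(C)CC(=O)C=C(C)[C@@H]1[C@@H](O[Si](C)(C)C(C)(C)C)CO | intermediate
8 | (4R)-4-{(1R)-1-[(tert-butyldimethylsilyl)oxy]-2-iodoethyl}-3,5,5-trimethylcyclohex-2-en-1-one | CC1(C)CC(=O)C=C(C)[C@@H]1[C@@H](O[Si](C)(C)C(C)(C)C)CI | intermediate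
9 | allyl acetoacetate (prop-2-en-1-yl 3-oxobutanoate) | CC(=O)CC(=O)OCC=C | starting material
10 | 4-(bromomethyl)furan-2(5H)-one | BrCC1=CC(=O)OC1 | starting material
11 | sodium lithium dianion of allyl acetoacetate | [Na+].[Li+].[CH2-]C(=O)[CH-]C(=O)OCC=C | intermediate
12 | prop-2-en-1-yl 3-oxo-5-(5-oxo-2,5-dihydrofuran-3-yl)pentanoate | C=CCOC(=O)CC(=O)CCC1=CC(=O)OC1 | intermediate
13 | prop-2-en-1-yl 2-{(2S)-2-[(tert-butyldimethylsilyl)oxy]-2-[(1R)-2,6,6-trimethyl-4-oxocyclohex-2-en-1-yl]ethyl}-3-oxo-5-(5-oxo-2,5-dihydrofuran-3-yl)pentanoate (both C8 epimers) | CC1(C)CC(=O)C=C(C)[C@@H]1[C@@H](O[Si](C)(C)C(C)(C)C)CC(C(=O)OCC=C)C(=O)CCC1=CC(=O)OC1 | intermediate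
14 | prop-2-en-1-yl (2E)-2-{(2S)-2-[(tert-butyldimethylsilyl)oxy]-2-[(1R)-2,6,6-trimethyl-4-oxocyclohex-2-en-1-yl]ethyl}-5-(5-oxo-2,5-dihydrofuran-3-yl)-3-{[(trifluoromethyl)sulfonyl]oxy}pent-2-enoate | CC1(C)CC(=O)C=C(C)[C@@H]1[C@@H](O[Si](C)(C)C(C)(C)C)C/C(C(=O)OCC=C)=C(\OS(=O)(=O)C(F)(F)F)CCC1=CC(=O)OC1 | intermediate
15 | (2E)-2-{(2S)-2-[(tert-butyldimethylsilyl)oxy]-2-[(1R)-2,6,6-trimethyl-4-oxocyclohex-2-en-1-yl]ethyl}-5-(5-oxo-2,5-dihydrofuran-3-yl)-3-{[(trifluoromethyl)sulfonyl]oxy}pent-2-enoic acid | CC1(C)CC(=O)C=C(C)[C@@H]1[C@@H](O[Si](C)(C)C(C)(C)C)C/C(C(=O)O)=C(\OS(=O)(=O)C(F)(F)F)CCC1=CC(=O)OC1 | intermediate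
16 | (5R,6S,10S)-6-[(tert-butyldimethylsilyl)oxy]-2-oxolabda-8,13-dien-15,16-olid-17-oic acid (cis-fused) | CC1(C)CC(=O)C[C@]2(C)C(CCC3=CC(=O)OC3)=C(C(=O)O)C[C@H](O[Si](C)(C)C(C)(C)C)[C@H]12 | intermediate
17 | (2S,5R,6S,10S)-6-[(tert-butyldimethylsilyl)oxy]-2,17-dihydroxylabda-8,13-dien-15,16-olide | CC1(C)C[C@H](O)C[C@]2(C)C(CCC3=CC(=O)OC3)=C(CO)C[C@H](O[Si](C)(C)C(C)(C)C)[C@H]12 | intermediate
18 | (2S,5R,6S,10S)-2,6,17-trihydroxylabda-8,13-dien-15,16-olide (CNP0293367.1) | CC1(C)C[C@H](O)C[C@]2(C)C(CCC3=CC(=O)OC3)=C(CO)C[C@H](O)[C@H]12 | target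

Total step count: 12. Longest linear sequence: 11 (steps 1–6 and 8–12).

Steps most likely to fail

Step 10. Hydride capture of the vinylpalladium species may outrun the slow insertion into the hindered β,β-disubstituted enone, so that the C9–O bond is simply hydrogenolysed and no ring forms. The fallback takes palladium out of the C–C bond formation and sets out from 13. PPh3, I2 and Et3N in MeCN should convert the β-keto ester into the β-iodo enoate F1. Its E/Z mixture is acceptable because the derived vinyl radical inverts rapidly. (Me3Si)3SiH with Et3B and air in toluene generates the C9 vinyl radical, whose 6-exo-trig addition to C10 should give the cis-fused bicyclic allyl ester F2. Pd(PPh3)4 with HCO2H and Et3N at 23 °C then removes the allyl group, and the route is rejoined at 16.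

Step 7. Proton transfer from the acidic ring CH2 of the bromobutenolide to the strongly basic dianion may compete with substitution, followed by loss of bromide and decomposition. The fallback sets out from 10 and uses a soft nucleophile. Sodium di-tert-butyl malonate (NaH, THF, 0 °C) should give the malonate adduct F3. TFA followed by heating in toluene removes both tert-butyl groups and one carboxyl group to give 3-(5-oxo-2,5-dihydrofuran-3-yl)propanoic acid F4. Activation with 1,1'-carbonyldiimidazole and C-acylation of Mg(O2CCH2CO2CH2CH=CH2)2 (Masamune–Brooks homologation) rejoins the route at 12.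

Step 8. The SN2 displacement at the β-branched iodide may be slow, which leaves room for O-alkylation and for vinylogous elimination of silanolate across C5–C6. The fallback sets out from 7 and replaces substitution by condensation. Dess–Martin periodinane should give the α-silyloxy aldehyde F5. Knoevenagel condensation with 12 (piperidinium acetate, CH2Cl2, 0 °C) gives the alkylidene β-keto ester F6. Conjugate reduction with Hantzsch ester in the same flask rejoins the route at 13.

Further compounds
F1 | step 10 | prop-2-en-1-yl 2-{(2S)-2-[(tert-butyldimethylsilyl)oxy]-2-[(1R)-2,6,6-trimethyl-4-oxocyclohex-2-en-1-yl]ethyl}-3-iodo-5-(5-oxo-2,5-dihydrofuran-3-yl)pent-2-enoate (E/Z mixture) | CC1(C)CC(=O)C=C(C)[C@@H]1[C@@H](O[Si](C)(C)C(C)(C)C)CC(C(=O)OCC=C)=C(I)CCC1=CC(=O)OC1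
F2 | step 10 | prop-2-en-1-yl (5R,6S,10S)-6-[(tert-butyldimethylsilyl)oxy]-2-oxolabda-8,13-dien-15,16-olid-17-oate (cis-fused) | CC1(C)CC(=O)C[C@]2(C)C(CCC3=CC(=O)OC3)=C(C(=O)OCC=C)C[C@H](O[Si](C)(C)C(C)(C)C)[C@H]12
F3 | step 7 | di-tert-butyl 2-[(5-oxo-2,5-dihydrofuran-3-yl)methyl]propanedioate | CC(C)(C)OC(=O)C(CC1=CC(=O)OC1)C(=O)OC(C)(C)C
F4 | step 7 | 3-(5-oxo-2,5-dihydrofuran-3-yl)propanoic acid | OC(=O)CCC1=CC(=O)OC1
F5 | step 8 | (2R)-2-[(tert-butyldimethylsilyl)oxy]-2-[(1R)-2,6,6-trimethyl-4-oxocyclohex-2-en-1-yl]acetaldehyde | CC1(C)CC(=O)C=C(C)[C@@H]1[C@@H](O[Si](C)(C)C(C)(C)C)C=O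
F6 | step 8 | prop-2-en-1-yl 2-{2-[(tert-butyldimethylsilyl)oxy]-2-[(1R)-2,6,6-trimethyl-4-oxocyclohex-2-en-1-yl]ethylidene}-3-oxo-5-(5-oxo-2,5-dihydrofuran-3-yl)pentanoate (E/Z mixture, C5 and C6 as in 7) | CC1(C)CC(=O)C=C(C)[C@@H]1[C@@H](O[Si](C)(C)C(C)(C)C)C=C(C(=O)OCC=C)C(=O)CCC1=CC(=O)OC1
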